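**Retrosynthetic overview**

1. Atom labels: the seven-membered ring holds C1 (CH–O ester), C2 (CH2), C3 (fusion C–CH3), C7 (fusion C–OH), C8 and C9 (CH2) and C10 (C(CH3)OH); the five-membered ring holds C3, C4 and C5 (CH2), C6 (CH–isopropyl) and C7.
2. Feature used: C2 is the single methylene between oxygenated C1 and the quaternary fusion carbon C3. Taking C2 out contracts the seven-membered ring to the six-membered ring of a cis-hydrindanone whose C1 carbonyl sits directly on C3, which is a desymmetrised 2-methylcyclohexane-1,3-dione.
3. Last disconnections: the ester at O–C1, hydride at C1 (trans-diol from the α-hydroxy ketone), oxygen at C10 (Rubottom oxidation) and methyl at C10 (enolate alkylation) lead back to the hydroazulenone 17.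
4. Key disconnection: C2–C3 and C1–C2, so that 17 comes from hydrindanone 13 and a CH2 unit from bis(phenylseleno)methane. The seven-membered ring is formed last, by one-carbon enlargement of the six-membered ring with migration of C3.
5. Hydrindanone 13: the C6–C7 bond is made by CuH-catalysed reductive aldol cyclisation of enone-dione 7, which closes the five-membered ring onto the six-membered ring of the starting dione and sets C3, C6 and C7. Compound 7 comes from 2-methylcyclohexane-1,3-dione by C-allylation, ozonolysis and Wittig reaction.

Key step: step 8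

Assumption: (R)-DTBM-SEGPHOS, 5,5'-bis[bis(3,5-di-tert-butyl-4-methoxyphenyl)phosphino]-4,4'-bi-1,3-benzodioxole, is taken to favour the enantiotopic carbonyl that leads to 10; if the opposite sense is found, the (S)-ligand is used and nothing else changes.

Remark on names: ring names use their own locants, while C1–C10 in the text are the labels above. The descriptor at the methyl-bearing fusion carbon (S in 10–13, R from 17 on) and at the isopropyl-bearing carbon (S in 10 and 11, R from 12 on) changes because substituent priorities change, not because the centre inverts.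

**Route**

Step 1
Reactants: 1 2-methylcyclohexane-1,3-dione; 2 allyl acetate
Product: 3 2-methyl-2-(prop-2-en-1-yl)cyclohexane-1,3-dione
Conditions: Pd(PPh3)4 (2 mol %), Et3N, THF, 23 °C
Reagents that add atoms: none
Why: Tsuji–Trost allylation, in which the soft enolate of the 1,3-dione attacks the π-allylpalladium complex at carbon (any O-allyl product re-ionises and ends as the C-allyl compound), and no stereocentre is formed because the two carbonyl arms are still equivalent.

Step 2
Reactants: 3 2-methyl-2-(prop-2-en-1-yl)cyclohexane-1,3-dione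
Product: 5 (1-methyl-2,6-dioxocyclohexyl)acetaldehyde, via secondary ozonide 4 (not isolated)
Conditions: O3, CH2Cl2, −78 °C; then PPh3, −78 → 23 °C
Reagents that add atoms: ozone O=[O+][O-]
Why: Ozonolysis with reductive work-up cleaves the only C=C bond to the aldehyde with loss of the terminal carbon, the non-enolisable diketone being inert to ozone.

Step 3
Reactants: 5 (1-methyl-2,6-dioxocyclohexyl)acetaldehyde; 6 1-(triphenylphosphoranylidene)propan-2-one
Product: 7 2-methyl-2-[(2E)-4-oxopent-2-en-1-yl]cyclohexane-1,3-dione
Conditions: CH2Cl2, 23 → 40 °C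
Reagents that add atoms: none
Why: Wittig olefination with a stabilised acyl ylide should react only with the aldehyde (the ketones beside the quaternary carbon do not react with such ylides) and give the E-enone, whose geometry is removed again in step 4.

Step 4
Reactants: 7 2-methyl-2-[(2E)-4-oxopent-2-en-1-yl]cyclohexane-1,3-dione
Product: 10 (1S,3aS,7aS)-1-acetyl-7a-hydroxy-3a-methyloctahydro-4H-inden-4-one, via copper enolate 8 (not isolated), via silyl ether 9 (not isolated)
Conditions: Cu(OAc)2·H2O (5 mol %), (R)-DTBM-SEGPHOS (5.5 mol %), (EtO)2MeSiH, toluene, −40 → 0 °C; then aq NH4F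
Reagents that add atoms: none
Why: CuH-catalysed reductive aldol cyclisation that desymmetrises the 1,3-dione: hydride adds to C5 of the enone, the (Z)-copper enolate attacks through C6 one of the two enantiotopic ring carbonyls in a chelated Zimmerman–Traxler arrangement so that the acetyl group is cis to the new C7 hydroxyl, the three-atom tether enforces the cis ring fusion (C3 methyl cis to C7–OH), the chiral bisphosphine on copper selects the carbonyl and with it the absolute configuration at C3, C6 and C7, and the silane turns over the copper alkoxide and so protects the aldol against retro-aldol cleavage until work-up.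

Step 5
Reactants: 10 (1S,3aS,7aS)-1-acetyl-7a-hydroxy-3a-methyloctahydro-4H-inden-4-one
Product: 11 (1S,3aS,7aS)-1-acetyl-3a-methyl-7a-[(triethylsilyl)oxy]octahydro-4H-inden-4-one
Conditions: Et3SiOTf, 2,6-lutidine, CH2Cl2, −78 → 0 °C
Reagents that add atoms: triethylsilyl trifluoromethanesulfonate CC[Si](CC)(CC)OS(=O)(=O)C(F)(F)F
Why: Silylation of a hindered tertiary alcohol with a silyl triflate and a weak hindered base should leave both ketones untouched at low temperature and block retro-aldol cleavage and β-elimination later, the triethylsilyl group being chosen because it should survive peracid, amide base and dilute acetic acid and is large enough to screen one face of the later seven-membered ring.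

Step 6
Reactants: 11 (1S,3aS,7aS)-1-acetyl-3a-methyl-7a-[(triethylsilyl)oxy]octahydro-4H-inden-4-one
Product: 12 (1R,3aS,7aS)-3a-methyl-1-(prop-1-en-2-yl)-7a-[(triethylsilyl)oxy]octahydro-4H-inden-4-one
Conditions: Zn, CH2Br2, TiCl4, THF, 0 °C (reagent preformed); then 11 in CH2Cl2, 0 → 23 °C
Reagents that add atoms: dibromomethane BrCBr
Why: Takai–Lombardo methylenation uses a non-basic titanium–zinc methylene reagent that should neither epimerise the acetyl-bearing C6 nor eliminate the β-silyloxy group, and it should convert the methyl ketone in preference to the C1 ketone, which lies in the ring beside quaternary C3.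

Step 7
Reactants: 12 (1R,3aS,7aS)-3a-methyl-1-(prop-1-en-2-yl)-7a-[(triethylsilyl)oxy]octahydro-4H-inden-4-one
Product: 13 (1R,3aS,7aS)-3a-methyl-1-(propan-2-yl)-7a-[(triethylsilyl)oxy]octahydro-4H-inden-4-one
Conditions: H2 (3 atm), RhCl(PPh3)3 (5 mol %), toluene–EtOH, 23 °C
Reagents that add atoms: none
Why: Homogeneous hydrogenation of the 1,1-disubstituted alkene with RhCl(PPh3)3 should not move the double bond into the ring, so C6 is untouched, while the hindered ketone and the silyl ether are inert and no stereocentre is formed.

Step 8
Reactants: 13 (1R,3aS,7aS)-3a-methyl-1-(propan-2-yl)-7a-[(triethylsilyl)oxy]octahydro-4H-inden-4-one; 14 bis(phenylseleno)methane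
Product: 17 (1R,3aR,8aS)-3a-methyl-1-(propan-2-yl)-8a-[(triethylsilyl)oxy]octahydroazulen-5(1H)-one, via hydroxy selenide 15 (not isolated), via selenone 16 (not isolated)
Conditions: 14, n-BuLi, THF, −78 °C; 13, −78 → −40 °C; AcOH; then MeOH, mCPBA (excess), 0 → 23 °C
Reagents that add atoms: none
Why: Selenium–lithium exchange on 14 gives PhSeCH2Li, a small and weakly basic organolithium that adds to the hindered C1 carbonyl (new bond C1–C2) to give carbinol 15, and peracid then oxidises selenium to the selenone 16 without the usual selenoxide elimination because C1 bears no hydrogen. Benzeneseleninate is a very good leaving group on the primary carbon C2, and its departure is concerted with a hydroxyl-assisted 1,2-shift of a ring carbon from C1 to C2 (new bond C2–C3), which restores the carbonyl at C1. The closest known reaction type is the one-carbon homologation of cycloalkanones through 1-(phenylselanylmethyl)cycloalkanols and their selenones, a semipinacol rearrangement of the Tiffeneau–Demjanov kind in which the more substituted α-carbon migrates. The seven-membered ring is not closed by a cyclisation: it arises from the six-membered ring by ring enlargement when the C1–C3 bond is exchanged for the C2–C3 bond. No stereocentre is formed, the transient carbinol centre at C1 is destroyed again, and C3 migrates with retention so that C3, C6 and C7 are carried through unchanged. The step needs migration of quaternary C3 and not of methylene C10, and shift and not oxirane closure; the first is secured by the better stabilisation of the developing positive charge at C2 by the fully substituted C3 and by relief of the congestion of the contiguous fully substituted carbons C1, C3 and C7, the second by running the oxidation without base so that the hydroxyl is never an alkoxide.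

Step 9
Reactants: 17 (1R,3aR,8aS)-3a-methyl-1-(propan-2-yl)-8a-[(triethylsilyl)oxy]octahydroazulen-5(1H)-one
Product: 19 (1R,3aR,8aS)-3a,6-dimethyl-1-(propan-2-yl)-8a-[(triethylsilyl)oxy]octahydroazulen-5(1H)-one (both C10 epimers), via lithium enolate 18 (not isolated)
Conditions: LiN(i-Pr)2, THF, −78 °C; MeI, DMPU, −78 → −20 °C
Reagents that add atoms: iodomethane CI
Why: Kinetic enolate alkylation, in which the amide base should remove a proton from C10 and not from C2 (neopentylic and shielded by quaternary C3) and iodomethane alkylates the enolate at carbon, the configuration at C10 being of no consequence because C10 is made planar again in step 10.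

Step 10
Reactants: 19 (1R,3aR,8aS)-3a,6-dimethyl-1-(propan-2-yl)-8a-[(triethylsilyl)oxy]octahydroazulen-5(1H)-one
Product: 20 trimethylsilyl enol ether of 19 with the C1=C10 double bond
Conditions: Me3SiI, (Me3Si)2NH, CH2Cl2, −20 → 23 °C
Reagents that add atoms: iodotrimethylsilane C[Si](C)(C)I
Why: Silyl enol ether formation under equilibrating conditions should give the more substituted C1=C10 enol ether, the C1=C2 isomer being disfavoured by the adjacent quaternary C3, and the stereocentre at C10 is erased.

Step 11
Reactants: 20 trimethylsilyl enol ether of 19 with the C1=C10 double bond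
Product: 22 (1R,3aR,6R,8aS)-6-hydroxy-3a,6-dimethyl-1-(propan-2-yl)-8a-[(triethylsilyl)oxy]octahydroazulen-5(1H)-one, via silyloxy oxirane 21 (not isolated)
Conditions: dimethyldioxirane, acetone–CH2Cl2, −40 → 0 °C; then AcOH, THF–H2O, 0 °C
Reagents that add atoms: dimethyldioxirane CC1(C)OO1
Why: Rubottom oxidation, in which dimethyldioxirane should epoxidise the electron-rich enol ether on the face opposite to the C7 triethylsilyloxy group and the C3 methyl group (both stand on the same face of the seven-membered ring and screen it), and hydrolysis of the silyloxy oxirane then gives the tertiary α-hydroxy ketone with the C10 hydroxyl trans to the C7 oxygen (C10 R).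

Step 12
Reactants: 22 (1R,3aR,6R,8aS)-6-hydroxy-3a,6-dimethyl-1-(propan-2-yl)-8a-[(triethylsilyl)oxy]octahydroazulen-5(1H)-one
Product: 23 (1R,3aR,5R,6R,8aS)-3a,6-dimethyl-1-(propan-2-yl)-8a-[(triethylsilyl)oxy]decahydroazulene-5,6-diol
Conditions: Zn(BH4)2, Et2O, −20 → 0 °C
Reagents that add atoms: none
Why: Chelation-controlled reduction, in which zinc bridges the C10 hydroxyl and the C1 carbonyl and hydride is delivered to C1 from the face of the C10 hydroxyl, anti to the C10 methyl group and to the screening C7 silyloxy group, so that the new C1 hydroxyl should be trans to the C10 hydroxyl (C1 R).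

Step 13
Reactants: 23 (1R,3aR,5R,6R,8aS)-3a,6-dimethyl-1-(propan-2-yl)-8a-[(triethylsilyl)oxy]decahydroazulene-5,6-diol; 24 4-methoxybenzoyl chloride
Product: 25 (1R,3aR,5R,6R,8aS)-6-hydroxy-3a,6-dimethyl-1-(propan-2-yl)-8a-[(triethylsilyl)oxy]decahydroazulen-5-yl 4-methoxybenzoate
Conditions: DMAP, pyridine, CH2Cl2, 0 → 23 °C
Reagents that add atoms: none
Why: DMAP-catalysed acylation with an acid chloride should esterify the secondary C1 hydroxyl with retention, while the tertiary C10 hydroxyl does not react under these conditions.

Step 14
Reactants: 25 (1R,3aR,5R,6R,8aS)-6-hydroxy-3a,6-dimethyl-1-(propan-2-yl)-8a-[(triethylsilyl)oxy]decahydroazulen-5-yl 4-methoxybenzoate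
Product: 26 (1R,3aR,5R,6R,8aS)-6,8a-dihydroxy-3a,6-dimethyl-1-(propan-2-yl)decahydroazulen-5-yl 4-methoxybenzoate
Conditions: HF·pyridine, THF, 0 → 23 °C
Reagents that add atoms: none
Why: Fluoride-mediated cleavage of the silyl ether, under which the aryl ester and the two tertiary alcohols should be stable and no stereocentre is touched.

**Compound list**

1 | 2-methylcyclohexane-1,3-dione | CC1C(=O)CCCC1=O | starting material
2 | allyl acetate | C=CCOC(C)=O | starting material
3 | 2-methyl-2-(prop-2-en-1-yl)cyclohexane-1,3-dione | C=CCC1(C)C(=O)CCCC1=O | intermediate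
4 | secondary ozonide of 3, 2-methyl-2-[(1,2,4-trioxolan-3-yl)methyl]cyclohexane-1,3-dione | CC1(CC2OCOO2)C(=O)CCCC1=O | intermediate
5 | (1-methyl-2,6-dioxocyclohexyl)acetaldehyde | O=CCC1(C)C(=O)CCCC1=O | intermediate
6 | 1-(triphenylphosphoranylidene)propan-2-one | CC(=O)C=P(c1ccccc1)(c1ccccc1)c1ccccc1 | starting material
7 | 2-methyl-2-[(2E)-4-oxopent-2-en-1-yl]cyclohexane-1,3-dione | CC(=O)/C=C/CC1(C)C(=O)CCCC1=O | intermediate
8 | (Z)-copper enolate formed from 7 by hydride addition at C5 (bisphosphine on copper not drawn) | C/C(O[Cu])=C/CCC1(C)C(=O)CCCC1=O | intermediate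
9 | diethoxy(methyl)silyl ether of 10 at the C7 oxygen | O=C1[C@@]2(C)CC[C@H](C(C)=O)[C@@]2(O[Si](C)(OCC)OCC)CCC1 | intermediate
10 | (1S,3aS,7aS)-1-acetyl-7a-hydroxy-3a-methyloctahydro-4H-inden-4-one (C3 methyl, C7 hydroxyl and C6 acetyl all cis) | O=C1[C@@]2(C)CC[C@H](C(C)=O)[C@@]2(O)CCC1 | intermediate
11 | (1S,3aS,7aS)-1-acetyl-3a-methyl-7a-[(triethylsilyl)oxy]octahydro-4H-inden-4-one | O=C1[C@@]2(C)CC[C@H](C(C)=O)[C@@]2(O[Si](CC)(CC)CC)CCC1 | intermediate
12 | (1R,3aS,7aS)-3a-methyl-1-(prop-1-en-2-yl)-7a-[(triethylsilyl)oxy]octahydro-4H-inden-4-one | O=C1[C@@]2(C)CC[C@H](C(C)=C)[C@@]2(O[Si](CC)(CC)CC)CCC1 | intermediate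
13 | (1R,3aS,7aS)-3a-methyl-1-(propan-2-yl)-7a-[(triethylsilyl)oxy]octahydro-4H-inden-4-one | O=C1[C@@]2(C)CC[C@H](C(C)C)[C@@]2(O[Si](CC)(CC)CC)CCC1 | intermediate
14 | bis(phenylseleno)methane | C([Se]c1ccccc1)[Se]c1ccccc1 | starting material
15 | hydroxy selenide: C1 carbinol of 13 carrying a CH2SePh group (C1 configuration not controlled and immaterial) | OC1(C[Se]c3ccccc3)[C@@]2(C)CC[C@H](C(C)C)[C@@]2(O[Si](CC)(CC)CC)CCC1 | intermediate
16 | selenone of 15 (CH2–SeO2Ph) | OC1(C[Se](=O)(=O)c3ccccc3)[C@@]2(C)CC[C@H](C(C)C)[C@@]2(O[Si](CC)(CC)CC)CCC1 | intermediate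
17 | (1R,3aR,8aS)-3a-methyl-1-(propan-2-yl)-8a-[(triethylsilyl)oxy]octahydroazulen-5(1H)-one (C1 ketone, C2 methylene) | O=C1C[C@@]2(C)CC[C@H](C(C)C)[C@@]2(O[Si](CC)(CC)CC)CCC1 | intermediate
18 | lithium enolate of 17 with the C1=C10 double bond | C1=C(O[Li])C[C@@]2(C)CC[C@H](C(C)C)[C@@]2(O[Si](CC)(CC)CC)CC1 | intermediate
19 | (1R,3aR,8aS)-3a,6-dimethyl-1-(propan-2-yl)-8a-[(triethylsilyl)oxy]octahydroazulen-5(1H)-one, both C10 epimers | O=C1C[C@@]2(C)CC[C@H](C(C)C)[C@@]2(O[Si](CC)(CC)CC)CCC1C | intermediate
20 | trimethylsilyl enol ether of 19 with the C1=C10 double bond | CC1=C(O[Si](C)(C)C)C[C@@]2(C)CC[C@H](C(C)C)[C@@]2(O[Si](CC)(CC)CC)CC1 | intermediate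
21 | silyloxy oxirane of 20, oxirane oxygen on the face opposite to the C7 silyloxy group | C[Si](C)(C)O[C@]12C[C@@]3(C)CC[C@H](C(C)C)[C@@]3(O[Si](CC)(CC)CC)CC[C@@]1(C)O2 | intermediate
22 | (1R,3aR,6R,8aS)-6-hydroxy-3a,6-dimethyl-1-(propan-2-yl)-8a-[(triethylsilyl)oxy]octahydroazulen-5(1H)-one | O=C1C[C@@]2(C)CC[C@H](C(C)C)[C@@]2(O[Si](CC)(CC)CC)CC[C@@]1(C)O | intermediate
23 | (1R,3aR,5R,6R,8aS)-3a,6-dimethyl-1-(propan-2-yl)-8a-[(triethylsilyl)oxy]decahydroazulene-5,6-diol (trans-diol) | O[C@@H]1C[C@@]2(C)CC[C@H](C(C)C)[C@@]2(O[Si](CC)(CC)CC)CC[C@@]1(C)O | intermediate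
24 | 4-methoxybenzoyl chloride | COc1ccc(C(Cl)=O)cc1 | starting material
25 | (1R,3aR,5R,6R,8aS)-6-hydroxy-3a,6-dimethyl-1-(propan-2-yl)-8a-[(triethylsilyl)oxy]decahydroazulen-5-yl 4-methoxybenzoate | COc1ccc(C(=O)O[C@@H]2C[C@@]3(C)CC[C@H](C(C)C)[C@@]3(O[Si](CC)(CC)CC)CC[C@@]2(C)O)cc1 | intermediate
26 | (1R,3aR,5R,6R,8aS)-6,8a-dihydroxy-3a,6-dimethyl-1-(propan-2-yl)decahydroazulen-5-yl 4-methoxybenzoate | COc1ccc(C(=O)O[C@@H]2C[C@@]3(C)CC[C@H](C(C)C)[C@@]3(O)CC[C@@]2(C)O)cc1 | target

**Step count and risks**

Total steps: 14. Longest linear sequence: 14 steps (1 to 26).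

Step 8, the key step, is the most likely to fail.
- What may go wrong: the organolithium may enolise the hindered C1 ketone instead of adding; the hydroxy selenone may close to a spiro-oxirane instead of undergoing the 1,2-shift; methylene C10 may migrate in competition with C3; excess peracid may oxidise the product ketone further (Baeyer–Villiger).
- Fallback: it sets out from 13. Bis(phenylthio)methyllithium (from bis(phenylthio)methane and n-BuLi, THF, −78 → 0 °C) is added to the C1 carbonyl to give the bis(phenylthio)methyl carbinol F1. CuOSO2CF3 (benzene complex) with i-Pr2NEt in warm benzene removes one thiolate; the sulfur-stabilised cation at the new carbon is a far better migration terminus than a primary centre and cannot end as an oxirane, and the shift of C3 should give the 2-(phenylthio) ketone F2. SmI2 in THF–MeOH at −78 °C cleaves the C–S bond, and the route is rejoined at 17.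

Step 11 is the second risk.
- What may go wrong: facial selectivity of the enol ether epoxidation may be poor or reversed, since it rests on a conformational argument for a flexible seven-membered ring; minor C1=C2 enol ether carried over from step 10 would be oxidised at C2.
- Fallback: it sets out from 19. Tf2O with 2,6-di-tert-butyl-4-methylpyridine in CH2Cl2 gives the more substituted enol triflate F3. Pd(OAc)2, PPh3, n-Bu3N and HCO2H in DMF reduce it to the trisubstituted C1=C10 alkene F4. mCPBA (NaHCO3, CH2Cl2, 0 °C) gives the epoxide F5 on the face which such a failure would have shown to be the accessible one, syn to the C7 silyloxy group. Dilute HClO4 in aqueous THF at 0 °C opens the oxirane at tertiary C10 with inversion; this places the C10 hydroxyl trans to the C7 oxygen and leaves the C1 oxygen where the trans-diol needs it. The route is rejoined at 23 and step 12 is not needed.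

Step 4 is the third risk.
- What may go wrong: discrimination between the two enantiotopic carbonyls may be insufficient; 1,2-reduction of the enone or conjugate reduction without cyclisation may compete; the tertiary aldol may undergo retro-aldol cleavage or dehydration during work-up.
- Fallback: it sets out from 7. Stoichiometric [(Ph3P)CuH]6 in toluene at −40 °C effects the same conjugate reduction and aldol cyclisation without a chiral ligand and should give racemic 10 with the same all-cis relative configuration, that is 10 together with its antipode ent-10 F6. The antipodes are separated by preparative chromatography on a chiral stationary phase (cellulose tris(3,5-dimethylphenylcarbamate)), and the route is rejoined at 10.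

**Further compounds**

F1 | step 8 | bis(phenylthio)methyl carbinol at C1 of 13 (C1 configuration not controlled) | OC1(C(Sc3ccccc3)Sc3ccccc3)[C@@]2(C)CC[C@H](C(C)C)[C@@]2(O[Si](CC)(CC)CC)CCC1
F2 | step 8 | 2-(phenylthio) derivative of 17 (C2 configuration not controlled) | O=C1C(Sc3ccccc3)[C@@]2(C)CC[C@H](C(C)C)[C@@]2(O[Si](CC)(CC)CC)CCC1
F3 | step 11 | enol triflate of 19 with the C1=C10 double bond | CC1=C(OS(=O)(=O)C(F)(F)F)C[C@@]2(C)CC[C@H](C(C)C)[C@@]2(O[Si](CC)(CC)CC)CC1
F4 | step 11 | C1=C10 alkene bearing the C10 methyl group | CC1=CC[C@@]2(C)CC[C@H](C(C)C)[C@@]2(O[Si](CC)(CC)CC)CC1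
F5 | step 11 | C1–C10 epoxide of F4 with the oxygen syn to the C7 silyloxy group | [C@@H]12C[C@@]3(C)CC[C@H](C(C)C)[C@@]3(O[Si](CC)(CC)CC)CC[C@]1(C)O2
F6 | step 4 | ent-10, (1R,3aR,7aR)-1-acetyl-7a-hydroxy-3a-methyloctahydro-4H-inden-4-one | O=C1[C@]2(C)CC[C@@H](C(C)=O)[C@]2(O)CCC1
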